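The constants used here are assumed, and the outcome is calculated.

The ratio I follow in this flask is the loss of starting material to homo dimer over its loss to intermediates A and B, both taken per minute at the start.

starting material 0.10 M; time 15 d

    intermediate B ⇌ intermediate D (K1 = 0.69, k1 = 0.013 min⁻¹)
    target ⇌ isomer of the product (K2 = 0.45, k2 = 0.0051 min⁻¹)
    intermediate A → target (k3 = 0.011 min⁻¹)
    intermediate B ⇌ intermediate C (K4 = 33, k4 = 0.13 min⁻¹)
    starting material → intermediate A (k5 = 0.016 min⁻¹)
    2 starting material → homo dimer (k6 = 0.036 M⁻¹ min⁻¹)
    intermediate C ⇌ intermediate A (K7 = 19, k7 = 0.0060 min⁻¹)
    intermediate D ⇌ intermediate E (K8 = 0.38, k8 = 0.013 min⁻¹)
    starting material → intermediate B (k9 = 0.027 min⁻¹)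

1. which holds at 15 d: what has brought the reaction to rest, or that it has not come to rest (forward and back rates have come level / all of the starting material has reacted / it is still moving)
2. amount of target at 15 d, in percent of the starting material charged
3. amount of isomer of the product at 15 d, in percent of the starting material charged

- a species is counted by the starting material in it: one homo dimer counts as two
- a doubled species enters its step squared and goes two at a time
- the reaction counts as stopped when no species that holds the starting material changes by six tenths of a point or more over the second half of the time
- run time (flask): 15 d

At the charge, the dimer step removes starting material at 0.00720 min⁻¹, two per turn counted, and the two first-order steps together remove it at 0.0430 min⁻¹. The first over the second I call the dimer ratio, and here it is 0.167.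

Does the flask stop? The half-life of starting material by the two first-order steps is 16.1 min, short against 15 d, so my answer for the end is all of the starting material has reacted.

Then how much became homo dimer? The ratio shrinks as the starting material falls: the dimer step goes with its square, the other two steps with its first power. I solve the two ends: for a small ratio the share of the charge lost grows in step with the ratio, and for a large one it nears the whole charge. Integrating over the fall joins them: the share is one minus the natural logarithm of one plus the ratio, divided by the ratio, which gives 7.54%, about half of the ratio.

Where does the rest go? The forward half-life of intermediate C by its step to intermediate A, 0.080 d, is short against 15 d, and so is the relaxation of target and isomer of the product, 0.703 h. The split of the rest is therefore thermodynamic control at 0.45, and I reckon 63.8% for target and 28.7% for isomer of the product.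

The forecast says all of the starting material has reacted, with 63.8% of target and 28.7% of isomer of the product, the remainder being “simply split between target and isomer”.

This flask gives all of the starting material has reacted, with 63.8% of target and 28.7% of isomer of the product, and its homo dimer reads 7.54% at 15.0 d. A flask charged with 0.40 M has a dimer ratio of 0.670, so the same formula gives a share of 23.5% and target of 52.8%. That flask reads 23.5% of homo dimer and 52.8% of target.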